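Ring A is opened at the bond between C5, which carries the ethylene bridge, and the neighbouring benzyl-bearing C4, so the arene unfolds into a linear 3,5,7-triketo ester. This uses the meta oxygens at C1 and C3 and the two identical 4-hydroxybenzyl groups at C4 and C6 flanking C5: they are the carbonyls and the C2 and C6 branches of one polyketide-like chain. In one pot the key step closes ring A by a chain C2-to-C7 aldol, expels the carboxyl carbon and aromatises. The precursor is an open-chain allyl 2,6-dibenzyl-9-aryl-3,5,7-trioxononanoate, whose allyl ester lets CO2 leave without hydroxide or strong acid.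

Key step: step 9

Assumption: the target is achiral, so no stereocentre has to be set. The centres at chain C2 and C6 and those of the cyclic ketols of the key step are enolisable or transient, so these compounds are handled as stereoisomer and tautomer mixtures and drawn as keto forms. Chain atoms are counted from the ester carbonyl (C1) to the carbon next to ring B (C9), and chain C2, C3, C4, C5, C6, C7 become ring A C4, C3, C2, C1, C6, C5.

Step 1
Reactants: 1 allyl acetoacetate; 2 4-(benzyloxy)benzyl chloride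
Product: 3 allyl 2-[4-(benzyloxy)benzyl]-3-oxobutanoate (racemic)
Conditions: 1 (1.5 equiv), K2CO3, NaI (cat.), acetone, reflux
Reagents that add atoms: none
Why: Acetoacetic ester alkylation, an SN2 C-alkylation of the potassium enolate by a reactive benzylic halide with iodide assistance; the excess of 1 holds back dialkylation, and the new C2 centre is racemic and enolisable, which does not matter.

Step 2
Reactants: 4 3-[4-(benzyloxy)phenyl]propanoic acid
Product: 6 3-[4-(benzyloxy)phenyl]-N-methoxy-N-methylpropanamide, via acyl imidazolide 5 (not isolated)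
Conditions: CDI, CH2Cl2, rt; then MeNH(OMe)·HCl, rt
Reagents that add atoms: N,O-dimethylhydroxylamine hydrochloride, CNOC.Cl
Why: Standard Weinreb amide formation by acyl transfer from the imidazolide to the amine, and the aryl benzyl ether is inert under these conditions.

Step 3
Reactants: 3 allyl 2-[4-(benzyloxy)benzyl]-3-oxobutanoate; 6 3-[4-(benzyloxy)phenyl]-N-methoxy-N-methylpropanamide
Product: 8 allyl 2-[4-(benzyloxy)benzyl]-7-[4-(benzyloxy)phenyl]-3,5-dioxoheptanoate (racemic), via dilithium dianion 7 (not isolated)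
Conditions: 3 (1.25 equiv), LiN(i-Pr)2 (LDA, 2.2 equiv per 3), THF, −78 to 0 °C; then 6, −78 to −20 °C; AcOH quench at −78 °C
Reagents that add atoms: none
Why: Acylation of a beta-keto ester dianion at its more basic terminal carbon (chain C4); the chelated adduct of the N-methoxy-N-methylamide lasts until the quench, so the more acidic product never protonates unreacted dianion, and staying at or below 0 °C avoids a Carroll-type [3,3] shift of the allyl ester enolate.

Step 4
Reactants: 9 3,4-dihydrocoumarin (chroman-2-one)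
Product: 10 6-bromochroman-2-one
Conditions: Br2 (1.05 equiv), AcOH, rt
Reagents that add atoms: bromine, BrBr
Why: Electrophilic aromatic bromination para to the ring oxygen, the position at which dihydrocoumarin is known to be substituted.

Step 5
Reactants: 10 6-bromochroman-2-one
Product: 11 3-(5-bromo-2-hydroxyphenyl)-N-methoxy-N-methylpropanamide
Conditions: MeNH(OMe)·HCl (1.5 equiv), i-PrMgCl (3.0 equiv), THF, −20 °C; then 10, −20 to 0 °C; cold 1 M HCl
Reagents that add atoms: N,O-dimethylhydroxylamine hydrochloride, CNOC.Cl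
Why: Aminolysis of an activated aryl lactone by the magnesium amide (Weinreb amide synthesis from esters); i-PrMgCl is used up by the amine salt before 10 is added, so the aryl bromide is not exchanged.

Step 6
Reactants: 11 3-(5-bromo-2-hydroxyphenyl)-N-methoxy-N-methylpropanamide
Product: 12 3-[2-(benzyloxy)-5-bromophenyl]-N-methoxy-N-methylpropanamide
Conditions: BnBr (1.2 equiv), K2CO3, DMF, rt to 50 °C
Reagents that add atoms: benzyl bromide, BrCc1ccccc1
Why: Williamson ether synthesis on the phenoxide, which also removes any chance of relactonisation.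

Step 7
Reactants: 2 4-(benzyloxy)benzyl chloride; 12 3-[2-(benzyloxy)-5-bromophenyl]-N-methoxy-N-methylpropanamide
Product: 14 3-{2-(benzyloxy)-5-[4-(benzyloxy)benzyl]phenyl}-N-methoxy-N-methylpropanamide, via benzylzinc chloride 13 (not isolated)
Conditions: 2 (1.4 equiv), Zn dust, LiCl, THF, 25 °C; then 12, Pd(OAc)2 (2 mol %), SPhos (4 mol %), THF, 25 to 50 °C
Reagents that add atoms: none
Why: Negishi sp3-sp2 coupling of a benzylic zinc chloride with an aryl bromide; it fixes the diarylmethane at ring B C5 without any regiochemical or statistical issue, and the organozinc does not attack the amide.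

Step 8
Reactants: 8 allyl 2-[4-(benzyloxy)benzyl]-7-[4-(benzyloxy)phenyl]-3,5-dioxoheptanoate; 14 3-{2-(benzyloxy)-5-[4-(benzyloxy)benzyl]phenyl}-N-methoxy-N-methylpropanamide
Product: 16 allyl 2,6-bis[4-(benzyloxy)benzyl]-9-{2-(benzyloxy)-5-[4-(benzyloxy)benzyl]phenyl}-3,5,7-trioxononanoate (stereoisomer mixture), via trilithium trianion 15 (not isolated)
Conditions: 8 (1.2 equiv), LiN(i-Pr)2 (LDA, 3.3 equiv per 8), THF, −78 to 0 °C; then 14, −78 to −30 °C; AcOH quench at −78 °C, cold dilute acid wash, short silica plug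
Reagents that add atoms: none
Why: Acylation of a poly-beta-carbonyl polyanion at its last-formed and most basic carbanion (chain C6), a known chain extension that also works for secondary terminal carbanions; the amide adduct holds until the cold acid quench, so the triketo ester never meets base, and C6 emerges as a labile, uncontrolled centre.

Step 9
Reactants: 16 allyl 2,6-bis[4-(benzyloxy)benzyl]-9-{2-(benzyloxy)-5-[4-(benzyloxy)benzyl]phenyl}-3,5,7-trioxononanoate
Product: 19 4,6-bis[4-(benzyloxy)benzyl]-5-(2-{2-(benzyloxy)-5-[4-(benzyloxy)benzyl]phenyl}ethyl)benzene-1,3-diol, via ketol allyl ester 17 (not isolated), via ketol acid 18 (not isolated)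
Conditions: Cs2CO3 (2.5 equiv), THF/i-PrOH 4:1, argon, 0 °C to rt; then Pd(PPh3)4 (5 mol %), morpholine (10 equiv), rt; then AcOH to pH 4–5, 40 °C
Reagents that add atoms: none
Why: Proposed new method: carbonate enolises 16, the doubly activated C2 adds to the C7 ketone, and ketol 17 is held as the caesium salt of its new cyclic 1,3-dione, which is several pKa units more acidic than the open-chain diketone and so pulls the reversible aldol forward. Pd(PPh3)4 then ionises the allyl ester at its oxygen-bound carbon, far from the crowded quaternary C2, morpholine takes up the allyl unit, and acetic acid frees beta-keto acid 18, which loses CO2, eliminates the C7 hydroxyl against the new C2 hydrogen and enolises at C3 and C5 to resorcinol 19. The closest known reactions are the mild-base aldol aromatisation of 3,5,7-triketo esters to resorcylates and the deallylation-decarboxylation of poly-beta-carbonyl allyl esters with zerovalent palladium and morpholine; what has not been shown is the aldol of a C2 that already bears a carbon substituent, where aromatisation has to pass through loss of the carboxyl group. Ring A closes by 6-exo-trig attack on the C7 carbonyl, enolexo if the nucleophile is written as the C1-C2 ester enolate and enolendo if written as the C2-C3 ketone enolate, and both modes are allowed for six-membered rings. The centres formed at C2 and C7 and the labile one at C6 need no control, because all three become sp2 carbons of the arene. The step needs selectivity among the possible folds: C8 has one activating carbonyl and is not enolised by carbonate, so the C8-to-C3 aldol is not fed; the C7 ketone is a better acceptor than the C1 ester, which disfavours the C6-to-C1 Claisen closure and lactonisation of the C5 enol to a 2-pyranone; keeping the carboxyl on C2 until the ring exists avoids the blind folding of a decarboxylated triketone; and the absence of strong acid avoids loss of a 4-benzyloxybenzyl cation from C2.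

Step 10
Reactants: 19 4,6-bis[4-(benzyloxy)benzyl]-5-(2-{2-(benzyloxy)-5-[4-(benzyloxy)benzyl]phenyl}ethyl)benzene-1,3-diol
Product: 20 2,4-bis[4-(benzyloxy)benzyl]-3-(2-{2-(benzyloxy)-5-[4-(benzyloxy)benzyl]phenyl}ethyl)-5-methoxyphenol
Conditions: MeI (0.9 equiv), K2CO3 (1.0 equiv), acetone, rt; recovered 19 resubmitted
Reagents that add atoms: iodomethane, CI
Why: Williamson O-methylation; the mirror plane of 19 through ring A C2 and C5 makes the two hydroxyls equivalent, so only one monoether can form, and a deficit of MeI keeps the dimethyl ether low while unreacted diol is separated and recycled.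

Step 11
Reactants: 20 2,4-bis[4-(benzyloxy)benzyl]-3-(2-{2-(benzyloxy)-5-[4-(benzyloxy)benzyl]phenyl}ethyl)-5-methoxyphenol
Product: 21 2,4-bis(4-hydroxybenzyl)-3-{2-[2-hydroxy-5-(4-hydroxybenzyl)phenyl]ethyl}-5-methoxyphenol (CNP0134121.0)
Conditions: H2 (1 atm), Pd/C (10 wt % Pd on carbon), THF/MeOH, rt
Reagents that add atoms: none
Why: Catalytic hydrogenolysis of four aryl benzyl ethers; the methyl ether, the diarylmethane carbons and the ethylene bridge are inert under these conditions.

Compound list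
1 | allyl acetoacetate | C=CCOC(=O)CC(C)=O | starting material
2 | 4-(benzyloxy)benzyl chloride | ClCc1ccc(OCc2ccccc2)cc1 | starting material
3 | allyl 2-[4-(benzyloxy)benzyl]-3-oxobutanoate (racemic) | C=CCOC(=O)C(Cc1ccc(OCc2ccccc2)cc1)C(C)=O | intermediate
4 | 3-[4-(benzyloxy)phenyl]propanoic acid | O=C(O)CCc1ccc(OCc2ccccc2)cc1 | starting material
5 | 3-[4-(benzyloxy)phenyl]-1-(imidazol-1-yl)propan-1-one (acyl imidazolide, not isolated) | O=C(CCc1ccc(OCc2ccccc2)cc1)n1ccnc1 | intermediate
6 | 3-[4-(benzyloxy)phenyl]-N-methoxy-N-methylpropanamide | CON(C)C(=O)CCc1ccc(OCc2ccccc2)cc1 | intermediate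
7 | dilithium dianion of 3, dienediolate form (not isolated) | [Li+].[Li+].C=CCOC([O-])=C(Cc1ccc(OCc2ccccc2)cc1)C([O-])=C | intermediate
8 | allyl 2-[4-(benzyloxy)benzyl]-7-[4-(benzyloxy)phenyl]-3,5-dioxoheptanoate (racemic) | C=CCOC(=O)C(Cc1ccc(OCc2ccccc2)cc1)C(=O)CC(=O)CCc1ccc(OCc2ccccc2)cc1 | intermediate
9 | 3,4-dihydrocoumarin (chroman-2-one) | O=C1CCc2ccccc2O1 | starting material
10 | 6-bromochroman-2-one | O=C1CCc2cc(Br)ccc2O1 | intermediate
11 | 3-(5-bromo-2-hydroxyphenyl)-N-methoxy-N-methylpropanamide | CON(C)C(=O)CCc1cc(Br)ccc1O | intermediate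
12 | 3-[2-(benzyloxy)-5-bromophenyl]-N-methoxy-N-methylpropanamide | CON(C)C(=O)CCc1cc(Br)ccc1OCc1ccccc1 | intermediate
13 | 4-(benzyloxy)benzylzinc chloride (not isolated) | Cl[Zn]Cc1ccc(OCc2ccccc2)cc1 | intermediate
14 | 3-{2-(benzyloxy)-5-[4-(benzyloxy)benzyl]phenyl}-N-methoxy-N-methylpropanamide | CON(C)C(=O)CCc1cc(Cc2ccc(OCc3ccccc3)cc2)ccc1OCc1ccccc1 | intermediate
15 | trilithium trianion of 8, trienetriolate form (not isolated) | [Li+].[Li+].[Li+].C=CCOC([O-])=C(Cc1ccc(OCc2ccccc2)cc1)C([O-])=CC([O-])=CCc1ccc(OCc2ccccc2)cc1 | intermediate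
16 | allyl 2,6-bis[4-(benzyloxy)benzyl]-9-{2-(benzyloxy)-5-[4-(benzyloxy)benzyl]phenyl}-3,5,7-trioxononanoate (C2 and C6 labile, stereoisomer mixture) | C=CCOC(=O)C(Cc1ccc(OCc2ccccc2)cc1)C(=O)CC(=O)C(Cc1ccc(OCc2ccccc2)cc1)C(=O)CCc1cc(Cc2ccc(OCc3ccccc3)cc2)ccc1OCc1ccccc1 | intermediate
17 | allyl 1,3-bis[4-(benzyloxy)benzyl]-2-(2-{2-(benzyloxy)-5-[4-(benzyloxy)benzyl]phenyl}ethyl)-2-hydroxy-4,6-dioxocyclohexane-1-carboxylate (diastereomer mixture, present as caesium dionate, not isolated) | C=CCOC(=O)C1(Cc2ccc(OCc3ccccc3)cc2)C(=O)CC(=O)C(Cc2ccc(OCc3ccccc3)cc2)C1(O)CCc1cc(Cc2ccc(OCc3ccccc3)cc2)ccc1OCc1ccccc1 | intermediate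
18 | 1,3-bis[4-(benzyloxy)benzyl]-2-(2-{2-(benzyloxy)-5-[4-(benzyloxy)benzyl]phenyl}ethyl)-2-hydroxy-4,6-dioxocyclohexane-1-carboxylic acid (diastereomer mixture, not isolated) | OC(=O)C1(Cc2ccc(OCc3ccccc3)cc2)C(=O)CC(=O)C(Cc2ccc(OCc3ccccc3)cc2)C1(O)CCc1cc(Cc2ccc(OCc3ccccc3)cc2)ccc1OCc1ccccc1 | intermediate
19 | 4,6-bis[4-(benzyloxy)benzyl]-5-(2-{2-(benzyloxy)-5-[4-(benzyloxy)benzyl]phenyl}ethyl)benzene-1,3-diol | Oc1cc(O)c(Cc2ccc(OCc3ccccc3)cc2)c(CCc2cc(Cc3ccc(OCc4ccccc4)cc3)ccc2OCc2ccccc2)c1Cc1ccc(OCc2ccccc2)cc1 | intermediate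
20 | 2,4-bis[4-(benzyloxy)benzyl]-3-(2-{2-(benzyloxy)-5-[4-(benzyloxy)benzyl]phenyl}ethyl)-5-methoxyphenol | COc1cc(O)c(Cc2ccc(OCc3ccccc3)cc2)c(CCc2cc(Cc3ccc(OCc4ccccc4)cc3)ccc2OCc2ccccc2)c1Cc1ccc(OCc2ccccc2)cc1 | intermediate
21 | 2,4-bis(4-hydroxybenzyl)-3-{2-[2-hydroxy-5-(4-hydroxybenzyl)phenyl]ethyl}-5-methoxyphenol (CNP0134121.0, achiral) | COc1cc(O)c(Cc2ccc(O)cc2)c(CCc2cc(Cc3ccc(O)cc3)ccc2O)c1Cc1ccc(O)cc1 | target

Total step count: 11.
Longest linear sequence: 8 steps (steps 4 to 11, from 9 to 21).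

Steps most likely to fail

Step 9. The crowded aldol equilibrium may stay on the side of the open chain. Deallylation and loss of CO2 would then precede ring closure, and the chain would fold without regiocontrol. Further drains are allyl transfer to the enolate carbon between the two ring carbonyls, lactonisation of the C5 enol onto C1, and Claisen closure.

The fallback uses known chemistry only. It sets out from 1, 6 and 14 and comes back at 19. The chain is built without the C2 benzyl group, so the fold is the established resorcylate-forming aldol in which C2 keeps a hydrogen. The missing benzyl group is added afterwards at the carbon freed by decarboxylation.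
- LiN(i-Pr)2 converts 1 into the dilithium dianion of allyl acetoacetate F1, which is acylated by 6 to allyl 7-[4-(benzyloxy)phenyl]-3,5-dioxoheptanoate F2.
- Three equivalents of LiN(i-Pr)2 give the trilithium trianion of the diketo ester F3. It takes up 14 at C6 to give allyl 6-[4-(benzyloxy)benzyl]-9-{2-(benzyloxy)-5-[4-(benzyloxy)benzyl]phenyl}-3,5,7-trioxononanoate F4.
- Cs2CO3 followed by AcOH should fold this chain to allyl 5-[4-(benzyloxy)benzyl]-6-(2-{2-(benzyloxy)-5-[4-(benzyloxy)benzyl]phenyl}ethyl)-2,4-dihydroxybenzoate F5.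
- Pd(PPh3)4 and morpholine release the corresponding 2,4-dihydroxybenzoic acid F6.
- Heating in DMSO removes CO2 to give 4-[4-(benzyloxy)benzyl]-5-(2-{2-(benzyloxy)-5-[4-(benzyloxy)benzyl]phenyl}ethyl)benzene-1,3-diol F7.
- Vilsmeier–Haack formylation (POCl3, DMF) goes to the only free position para to a hydroxyl and gives the 2,4-dihydroxybenzaldehyde F8.
- Excess 4-(benzyloxy)phenylmagnesium bromide gives the racemic diarylmethanol F9.
- Ionic reduction (Et3SiH, CF3CO2H, CH2Cl2, low temperature) gives 19.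

Step 8. Three things may go wrong: proton transfer from the enolisable amide to the secondary C6 carbanion, incomplete third deprotonation, or premature cyclisation of the triketo ester during work-up.

The fallback replaces acylation by aldol addition and oxidation. It sets out from 14 and 15 and comes back at 16.
- i-Bu2AlH reduces 14 to 3-{2-(benzyloxy)-5-[4-(benzyloxy)benzyl]phenyl}propanal F10.
- Trianion 15 adds to this more reactive and less acidic electrophile at −78 °C. The product is allyl 2,6-bis[4-(benzyloxy)benzyl]-9-{2-(benzyloxy)-5-[4-(benzyloxy)benzyl]phenyl}-7-hydroxy-3,5-dioxononanoate F11.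
- Dess–Martin oxidation under buffered conditions gives 16.

Step 10. Over-methylation to the diether and some C-methylation at ring A C2 may erode the monoether, since the two hydroxyls react independently.

The fallback replaces statistical protection by exhaustive methylation and self-limiting demethylation. It sets out from 19 and comes back at 21.
- Excess MeI and K2CO3 give the 1,3-dimethoxy tetrabenzyl ether F12.
- H2 over Pd/C gives the tetraphenol dimethyl ether F13.
- NaSEt in hot DMF removes one methyl group by SN2 attack. The phenoxide formed on ring A deactivates the second methoxy group, so the reaction should stop at 21.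

Further compounds
F1 | step 9 | dilithium dianion of allyl acetoacetate | [Li+].[Li+].C=CCOC([O-])=CC([O-])=C
F2 | step 9 | allyl 7-[4-(benzyloxy)phenyl]-3,5-dioxoheptanoate | C=CCOC(=O)CC(=O)CC(=O)CCc1ccc(OCc2ccccc2)cc1
F3 | step 9 | trilithium trianion of the diketo ester F2 | [Li+].[Li+].[Li+].C=CCOC([O-])=CC([O-])=CC([O-])=CCc1ccc(OCc2ccccc2)cc1
F4 | step 9 | allyl 6-[4-(benzyloxy)benzyl]-9-{2-(benzyloxy)-5-[4-(benzyloxy)benzyl]phenyl}-3,5,7-trioxononanoate (racemic, C6 labile) | C=CCOC(=O)CC(=O)CC(=O)C(Cc1ccc(OCc2ccccc2)cc1)C(=O)CCc1cc(Cc2ccc(OCc3ccccc3)cc2)ccc1OCc1ccccc1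
F5 | step 9 | allyl 5-[4-(benzyloxy)benzyl]-6-(2-{2-(benzyloxy)-5-[4-(benzyloxy)benzyl]phenyl}ethyl)-2,4-dihydroxybenzoate | C=CCOC(=O)c1c(O)cc(O)c(Cc2ccc(OCc3ccccc3)cc2)c1CCc1cc(Cc2ccc(OCc3ccccc3)cc2)ccc1OCc1ccccc1
F6 | step 9 | 5-[4-(benzyloxy)benzyl]-6-(2-{2-(benzyloxy)-5-[4-(benzyloxy)benzyl]phenyl}ethyl)-2,4-dihydroxybenzoic acid | OC(=O)c1c(O)cc(O)c(Cc2ccc(OCc3ccccc3)cc2)c1CCc1cc(Cc2ccc(OCc3ccccc3)cc2)ccc1OCc1ccccc1
F7 | step 9 | 4-[4-(benzyloxy)benzyl]-5-(2-{2-(benzyloxy)-5-[4-(benzyloxy)benzyl]phenyl}ethyl)benzene-1,3-diol | Oc1cc(O)c(Cc2ccc(OCc3ccccc3)cc2)c(CCc2cc(Cc3ccc(OCc4ccccc4)cc3)ccc2OCc2ccccc2)c1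
F8 | step 9 | 5-[4-(benzyloxy)benzyl]-6-(2-{2-(benzyloxy)-5-[4-(benzyloxy)benzyl]phenyl}ethyl)-2,4-dihydroxybenzaldehyde | O=Cc1c(O)cc(O)c(Cc2ccc(OCc3ccccc3)cc2)c1CCc1cc(Cc2ccc(OCc3ccccc3)cc2)ccc1OCc1ccccc1
F9 | step 9 | 4-{[4-(benzyloxy)phenyl](hydroxy)methyl}-6-[4-(benzyloxy)benzyl]-5-(2-{2-(benzyloxy)-5-[4-(benzyloxy)benzyl]phenyl}ethyl)benzene-1,3-diol (racemic) | OC(c1ccc(OCc2ccccc2)cc1)c1c(O)cc(O)c(Cc2ccc(OCc3ccccc3)cc2)c1CCc1cc(Cc2ccc(OCc3ccccc3)cc2)ccc1OCc1ccccc1
F10 | step 8 | 3-{2-(benzyloxy)-5-[4-(benzyloxy)benzyl]phenyl}propanal | O=CCCc1cc(Cc2ccc(OCc3ccccc3)cc2)ccc1OCc1ccccc1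
F11 | step 8 | allyl 2,6-bis[4-(benzyloxy)benzyl]-9-{2-(benzyloxy)-5-[4-(benzyloxy)benzyl]phenyl}-7-hydroxy-3,5-dioxononanoate (stereoisomer mixture) | C=CCOC(=O)C(Cc1ccc(OCc2ccccc2)cc1)C(=O)CC(=O)C(Cc1ccc(OCc2ccccc2)cc1)C(O)CCc1cc(Cc2ccc(OCc3ccccc3)cc2)ccc1OCc1ccccc1
F12 | step 10 | 2,4-bis[4-(benzyloxy)benzyl]-3-(2-{2-(benzyloxy)-5-[4-(benzyloxy)benzyl]phenyl}ethyl)-1,5-dimethoxybenzene | COc1cc(OC)c(Cc2ccc(OCc3ccccc3)cc2)c(CCc2cc(Cc3ccc(OCc4ccccc4)cc3)ccc2OCc2ccccc2)c1Cc1ccc(OCc2ccccc2)cc1
F13 | step 10 | 2-{2-[2,6-bis(4-hydroxybenzyl)-3,5-dimethoxyphenyl]ethyl}-4-(4-hydroxybenzyl)phenol | COc1cc(OC)c(Cc2ccc(O)cc2)c(CCc2cc(Cc3ccc(O)cc3)ccc2O)c1Cc1ccc(O)cc1
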